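**Retrosynthetic overview**

- The C9 and C9' carbinols come from a diester (i-Bu2AlH), and the C1'–C7' bond from a Heck coupling of a C1' aryl triflate with methyl acrylate.
- The feature used: in ring B the ring oxygen on C4' is para to C1'. Ring B can therefore be carried as a 4,4-dimethoxycyclohexa-2,5-dienone with C1' as the carbonyl carbon, C4' as the ketal carbon, C3' as the unsubstituted beta carbon and C5' as the methoxylated beta carbon.
- Ring C is cut at C8–C3' and C4'–O. The alkoxide enolate of an (R)-beta-hydroxy ester (ring A plus C7–C8–C9) adds to the dienone, the C7 hydroxyl replaces one ketal methoxy group, and loss of the other rearomatises ring B to a C1' phenol.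
- C7 is set by asymmetric hydrogenation of the aryl beta-keto ester; C8 is set by equilibration to the 2,3-trans ester.
- Ring order: ring A is bought, ring B is bought as 3,4-dimethoxyphenol (dearomatised, then rearomatised in the key step), ring C is closed in the key step.

Key step: step 3

Assumption: methyl 3-oxo-3-(3,4,5-trimethoxyphenyl)propanoate is taken as a catalogue compound (otherwise it is one step from 3,4,5-trimethoxyacetophenone, NaH and dimethyl carbonate).

**Step 1**
Reactants: 1 methyl 3-oxo-3-(3,4,5-trimethoxyphenyl)propanoate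
Product: 2 methyl (3R)-3-hydroxy-3-(3,4,5-trimethoxyphenyl)propanoate
Conditions: RuCl2[(S)-BINAP] (0.5 mol %), H2 (50 bar), MeOH, 50 °C
Reagents that add atoms: none
Why: Noyori asymmetric hydrogenation of a beta-keto ester, in which the substrate chelates ruthenium through both carbonyl groups and the (S)-BINAP ligand should direct hydride to the face that gives the R carbinol (the aryl group outranks CH2CO2Me, so the descriptor is opposite to that obtained with the same ligand in the alkyl series).

**Step 2**
Reactants: 3 3,4-dimethoxyphenol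
Product: 4 3,4,4-trimethoxycyclohexa-2,5-dien-1-one
Conditions: PhI(OAc)2 (1.1 equiv), MeOH, 0 → 23 °C
Reagents that add atoms: methanol, CO
Why: Oxidative dearomatisation of a para-methoxyphenol by trivalent iodine, in which ligand exchange at iodine and loss of PhI give a phenoxonium ion stabilised by the para methoxy group and methanol captures it at C4 to give the quinone monoketal.

**Step 3**
Reactants: 2 methyl (3R)-3-hydroxy-3-(3,4,5-trimethoxyphenyl)propanoate; 4 3,4,4-trimethoxycyclohexa-2,5-dien-1-one
Product: 8 methyl (2R,3R)-5-hydroxy-7-methoxy-2-(3,4,5-trimethoxyphenyl)-2,3-dihydro-1-benzofuran-3-carboxylate (2,3-trans), via Michael adduct 5 (not isolated), via bicyclic mixed ketal 6 (not isolated), via C3-epimeric ester mixture 7 (not isolated)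
Conditions: LiN(i-Pr)2 (2.2 equiv), THF, −78 °C; 4, −78 → −20 °C; AcOH, aqueous wash; crude in PhMe, CSA (10 mol %), 4 Å MS, 23 → 50 °C; then NaOMe (3 equiv), MeOH, 23 °C, Ar; AcOH
Reagents that add atoms: none
Why: Proposed new method: two equivalents of LiN(i-Pr)2 should turn 2 into its chelated lithium alkoxide enolate (the dianion of Fráter–Seebach alkylations), whose C8 adds 1,4 to the only unsubstituted enone carbon of 4 (the future C3') to give 5; the closest known reaction types are Michael additions of stabilised enolates to quinone monoketals and the acid-induced cyclisation and aromatisation of their 1,3-dicarbonyl adducts to 5-hydroxybenzofurans. Anhydrous CSA then ionises the allylic ketal to the C4' oxocarbenium ion, the C7 hydroxyl captures it in a 5-exo-trig closure of ring C (mixed ketal 6), and loss of the second methanol across C3'–C4' followed by enolisation of the C1' ketone rearomatises ring B (7). C7 keeps its R configuration because its C–O bond is never broken (the ring oxygen is the alcohol oxygen of 2), and C8, which is alpha to the ester and benzylic, is set by NaOMe equilibration to the more stable 2,3-trans ester whatever the facial course of the addition. The step needs conjugate addition at C3' in preference to carbonyl attack and to attack at C5': the methoxy group makes C5' a vinylogous ester carbon, and a kinetic carbonyl adduct, being a lithium aldolate, should revert and drain to the conjugate adduct on warming to −20 °C. It also needs ketal exchange before elimination, which is why the acid stage is run without methanol or water, so that the C7 hydroxyl is the only nucleophile near the oxocarbenium ion.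

**Step 4**
Reactants: 8 methyl (2R,3R)-5-hydroxy-7-methoxy-2-(3,4,5-trimethoxyphenyl)-2,3-dihydro-1-benzofuran-3-carboxylate
Product: 9 methyl (2R,3R)-7-methoxy-5-(trifluoromethylsulfonyloxy)-2-(3,4,5-trimethoxyphenyl)-2,3-dihydro-1-benzofuran-3-carboxylate
Conditions: Tf2O (1.2 equiv), pyridine (3 equiv), CH2Cl2, −20 → 0 °C
Reagents that add atoms: trifluoromethanesulfonic anhydride, O=S(=O)(OS(=O)(=O)C(F)(F)F)C(F)(F)F
Why: O-sulfonylation of the only free hydroxyl (the C1' phenol) by Tf2O with pyridine as base, under which the ester, the aryl ethers and both stereocentres should remain untouched.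

**Step 5**
Reactants: 9 methyl (2R,3R)-7-methoxy-5-(trifluoromethylsulfonyloxy)-2-(3,4,5-trimethoxyphenyl)-2,3-dihydro-1-benzofuran-3-carboxylate; 10 methyl acrylate
Product: 11 methyl (2R,3R)-7-methoxy-5-[(E)-3-methoxy-3-oxoprop-1-en-1-yl]-2-(3,4,5-trimethoxyphenyl)-2,3-dihydro-1-benzofuran-3-carboxylate
Conditions: Pd(OAc)2 (5 mol %), dppp (6 mol %), Et3N (2 equiv), DMF, 90 °C
Reagents that add atoms: none
Why: Mizoroki–Heck reaction, in which zerovalent palladium formed in situ inserts into the aryl triflate, the acrylate inserts syn with the aryl group going to its beta carbon, and syn beta-hydride elimination gives the E cinnamate, while C8 already has its thermodynamic trans configuration and cannot be displaced by the amine base.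

**Step 6**
Reactants: 11 methyl (2R,3R)-7-methoxy-5-[(E)-3-methoxy-3-oxoprop-1-en-1-yl]-2-(3,4,5-trimethoxyphenyl)-2,3-dihydro-1-benzofuran-3-carboxylate
Product: 12 (−)-(7R,8S,7'E)-3,4,5,5'-tetramethoxy-4',7-epoxy-8,3'-neolign-7'-ene-9,9'-diol, i.e. (E)-3-[(2R,3S)-3-(hydroxymethyl)-7-methoxy-2-(3,4,5-trimethoxyphenyl)-2,3-dihydro-1-benzofuran-5-yl]prop-2-en-1-ol
Conditions: i-Bu2AlH (6 equiv), CH2Cl2, −78 → 0 °C; aq. potassium sodium tartrate
Reagents that add atoms: none
Why: Hydride reduction of both esters by i-Bu2AlH, which should take the saturated ester and, by 1,2-addition, the cinnamate to the primary alcohols without touching the alkene or the benzylic aryl ether, the C8 descriptor changing from R to S only because CH2OH ranks below C7.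

**Compound list**

1 | methyl 3-oxo-3-(3,4,5-trimethoxyphenyl)propanoate | COC(=O)CC(=O)c1cc(OC)c(OC)c(OC)c1 | starting material
2 | methyl (3R)-3-hydroxy-3-(3,4,5-trimethoxyphenyl)propanoate | COC(=O)C[C@@H](O)c1cc(OC)c(OC)c(OC)c1 | intermediate
3 | 3,4-dimethoxyphenol | COc1ccc(O)cc1OC | starting material
4 | 3,4,4-trimethoxycyclohexa-2,5-dien-1-one | COC1=CC(=O)C=CC1(OC)OC | intermediate
5 | Michael adduct, methyl (3R)-3-hydroxy-2-(2,2,3-trimethoxy-5-oxocyclohex-3-en-1-yl)-3-(3,4,5-trimethoxyphenyl)propanoate (mixture at C2 and at the ring carbon) | COC(=O)C([C@@H](O)c1cc(OC)c(OC)c(OC)c1)C1CC(=O)C=C(OC)C1(OC)OC | intermediate (not isolated)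
6 | bicyclic mixed ketal, methyl (2R)-7,7a-dimethoxy-5-oxo-2-(3,4,5-trimethoxyphenyl)-2,3,3a,4,5,7a-hexahydro-1-benzofuran-3-carboxylate (mixture at C3, C3a, C7a) | COC(=O)C1C2CC(=O)C=C(OC)C2(OC)O[C@H]1c1cc(OC)c(OC)c(OC)c1 | intermediate (not isolated)
7 | C3-epimeric ester mixture, methyl (2R)-5-hydroxy-7-methoxy-2-(3,4,5-trimethoxyphenyl)-2,3-dihydro-1-benzofuran-3-carboxylate (2,3-cis and 2,3-trans) | COc1cc([C@@H]2Oc3c(OC)cc(O)cc3C2C(=O)OC)cc(OC)c1OC | intermediate (not isolated)
8 | methyl (2R,3R)-5-hydroxy-7-methoxy-2-(3,4,5-trimethoxyphenyl)-2,3-dihydro-1-benzofuran-3-carboxylate (2,3-trans) | COc1cc([C@@H]2Oc3c(OC)cc(O)cc3[C@H]2C(=O)OC)cc(OC)c1OC | intermediate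
9 | methyl (2R,3R)-7-methoxy-5-(trifluoromethylsulfonyloxy)-2-(3,4,5-trimethoxyphenyl)-2,3-dihydro-1-benzofuran-3-carboxylate | COc1cc([C@@H]2Oc3c(OC)cc(OS(=O)(=O)C(F)(F)F)cc3[C@H]2C(=O)OC)cc(OC)c1OC | intermediate
10 | methyl acrylate | COC(=O)C=C | starting material
11 | methyl (2R,3R)-7-methoxy-5-[(E)-3-methoxy-3-oxoprop-1-en-1-yl]-2-(3,4,5-trimethoxyphenyl)-2,3-dihydro-1-benzofuran-3-carboxylate | COc1cc([C@@H]2Oc3c(OC)cc(/C=C/C(=O)OC)cc3[C@H]2C(=O)OC)cc(OC)c1OC | intermediate
12 | (−)-(7R,8S,7'E)-3,4,5,5'-tetramethoxy-4',7-epoxy-8,3'-neolign-7'-ene-9,9'-diol | COc1cc([C@@H]2Oc3c(OC)cc(/C=C/CO)cc3[C@H]2CO)cc(OC)c1OC | target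

**Step count**

Total: 6 steps. Longest linear sequence: 5 steps (steps 1, 3, 4, 5, 6).

**Steps most likely to fail**

Step 3 (proposed new method). What may go wrong:
- the hard lithium enolate may attack the carbonyl of 4 instead of C3';
- the lithium aldolate may fragment by retro-aldol cleavage on warming;
- methanol may be lost across C3'–C4' before the C7 hydroxyl has entered the ketal, which leaves a C4' methyl ether;
- methoxide may open ring C by beta-elimination during the equilibration.

The fallback uses known chemistry, sets out from 1 and 4 and returns at 8. The potassium enolate of keto ester 1 (KOt-Bu cat., THF) is added to monoketal 4, a Michael addition of a 1,3-dicarbonyl compound to a quinone monoketal. Treating the crude adduct with TsOH in PhMe should cyclise the enol oxygen onto the ketal carbon and aromatise both rings to methyl 5-hydroxy-7-methoxy-2-(3,4,5-trimethoxyphenyl)-1-benzofuran-3-carboxylate F1. Mg in MeOH should then reduce the C2=C3 bond of this vinylogous carbonate with thermodynamic protonation to the racemic 2,3-trans dihydro ester F2. Resolution of F2 by preparative chromatography on a chiral stationary phase would deliver 8, and the route continues with step 4.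

Step 5. What may go wrong:
- oxidative addition into the electron-rich aryl triflate may be slow;
- S–O cleavage of the triflate may return phenol 8;
- the amine at 90 °C may open ring C by beta-elimination from the C8 enolate.

The fallback sets out from 9 and returns at 12. It is a base-free Stille coupling of 9 with (E)-3-(tributylstannyl)prop-2-en-1-ol (Pd(PPh3)4, a zerovalent palladium complex, with LiCl in dioxane at 90 °C). This brings in the side chain at the alcohol oxidation level and should give methyl (2R,3R)-5-[(E)-3-hydroxyprop-1-en-1-yl]-7-methoxy-2-(3,4,5-trimethoxyphenyl)-2,3-dihydro-1-benzofuran-3-carboxylate F3. Reduction of the remaining ester of F3 with i-Bu2AlH (CH2Cl2, −78 → 0 °C) would give target 12 directly.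

Step 1. What may go wrong: enantioface discrimination may be incomplete with the electron-rich aryl ketone, and any erosion is carried unchanged to the target.

The fallback sets out from 1 and returns at 2.
- NaBH4 in MeOH at 0 °C reduces 1 to racemic methyl 3-hydroxy-3-(3,4,5-trimethoxyphenyl)propanoate F4.
- Kinetic resolution with Burkholderia cepacia lipase and vinyl acetate in t-BuOMe should acylate the R enantiomer (aryl as the large group, CH2CO2Me as the medium group) to methyl (3R)-3-acetoxy-3-(3,4,5-trimethoxyphenyl)propanoate F5, which is separated from the unreacted S alcohol.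
- Lipase-catalysed methanolysis of F5 (Candida antarctica lipase B, MeOH, t-BuOMe) avoids base-induced elimination to the cinnamate and would give 2.

**Further compounds**

F1 | step 3 | methyl 5-hydroxy-7-methoxy-2-(3,4,5-trimethoxyphenyl)-1-benzofuran-3-carboxylate | COC(=O)c1c(-c2cc(OC)c(OC)c(OC)c2)oc2c(OC)cc(O)cc12
F2 | step 3 | racemic trans-methyl 5-hydroxy-7-methoxy-2-(3,4,5-trimethoxyphenyl)-2,3-dihydro-1-benzofuran-3-carboxylate (8 plus its 2S,3S enantiomer) | COc1cc([C@@H]2Oc3c(OC)cc(O)cc3[C@H]2C(=O)OC)cc(OC)c1OC.COc1cc([C@H]2Oc3c(OC)cc(O)cc3[C@@H]2C(=O)OC)cc(OC)c1OC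
F3 | step 5 | methyl (2R,3R)-5-[(E)-3-hydroxyprop-1-en-1-yl]-7-methoxy-2-(3,4,5-trimethoxyphenyl)-2,3-dihydro-1-benzofuran-3-carboxylate | COc1cc([C@@H]2Oc3c(OC)cc(/C=C/CO)cc3[C@H]2C(=O)OC)cc(OC)c1OC
F4 | step 1 | racemic methyl 3-hydroxy-3-(3,4,5-trimethoxyphenyl)propanoate | COC(=O)CC(O)c1cc(OC)c(OC)c(OC)c1
F5 | step 1 | methyl (3R)-3-acetoxy-3-(3,4,5-trimethoxyphenyl)propanoate | COC(=O)C[C@@H](OC(C)=O)c1cc(OC)c(OC)c(OC)c1
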